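**Retrosynthetic overview**

1. The C3 side chain comes from a Z-selective Still–Gennari olefination of a C3 phosphonoacetate (8,9-diol held as acetonide) with (R)-2-(angeloyloxy)butanal; the phosphonoacetate is installed by Mitsunobu inversion of a 3β-ol.
2. The 3β,8α,9α-triol comes from a 9α-hydroxy-3,8-dione (LiBH(sBu)3), made by Rubottom oxidation of the Δ8 silyl enol ether that Li/NH3 reduction of a Δ9(10)-8-enone delivers (this sets the trans ring fusion).
3. The enone comes from a cis-decalin methyl enol ether formed by anionic oxy-Cope rearrangement of a 2-vinylbicyclo[2.2.2]oct-5-en-2-ol (C1–C10 made, C3–C8 broken).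
4. The bicyclo[2.2.2]octenone comes from a Diels–Alder reaction of a 1-methoxy-2-silyloxycyclohexa-1,3-diene with an acetylene equivalent, anti to the isopropenyl group (sets C5); the diene is made from (S)-carvone by MeLi addition, oxidative transposition and α′-methoxylation.
5. Ring order: carvone ring, then the bicyclo[2.2.2]octene (Diels–Alder), then rings A and B of the decalin together in the oxy-Cope step.

Assumption: decalin positions follow eremophilane numbering (ring A = C1–C5 and C10, ring B = C5–C10; β = face of the C5 methyl); phenyl vinyl sulfoxide, the racemic oxaziridine, angelic acid and [bis(2,2,2-trifluoroethoxy)phosphoryl]acetic acid are bought.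

**Step 1**
Reactants: 1 (S)-(+)-carvone
Product: 2 (1S,5S)-1,2-dimethyl-5-(prop-1-en-2-yl)cyclohex-2-en-1-ol (major C1 epimer)
Conditions: MeLi, Et2O, −78 → 0 °C; H2O
Reagents that add atoms: methyllithium, [Li]C
Why: Clean 1,2-addition of the organolithium to the enone carbonyl; the new carbinol centre is erased in step 2, so its configuration does not matter.

**Step 2**
Reactants: 2 (1S,5S)-1,2-dimethyl-5-(prop-1-en-2-yl)cyclohex-2-en-1-ol
Product: 3 (5R)-2,3-dimethyl-5-(prop-1-en-2-yl)cyclohex-2-en-1-one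
Conditions: [C5H5NH][CrO3Cl], silica gel, CH2Cl2, 23 °C
Reagents that add atoms: pyridinium chlorochromate, [O-][Cr](=O)(=O)Cl.c1cc[nH+]cc1
Why: Dauben oxidative 1,3-transposition: the tertiary allylic chromate ester undergoes a [3,3] shift that places a chromate oxygen on the former β-carbon and is then oxidised to the transposed enone; the C5 stereocentre is untouched.

**Step 3**
Reactants: 3 (5R)-2,3-dimethyl-5-(prop-1-en-2-yl)cyclohex-2-en-1-one
Product: 4 (5S,6S)-6-hydroxy-2,3-dimethyl-5-(prop-1-en-2-yl)cyclohex-2-en-1-one (trans isomer major)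
Conditions: KN(SiMe3)2, THF, −78 °C; racemic trans-2-(phenylsulfonyl)-3-phenyloxaziridine, −78 °C; AcOH
Reagents that add atoms: 2-(phenylsulfonyl)-3-phenyloxaziridine, O=S(=O)(N1OC1c1ccccc1)c1ccccc1
Why: Kinetic α′-deprotonation gives the cross-conjugated enolate, which is hydroxylated at C6 (Davis oxidation); the C6 configuration is irrelevant because C6 becomes sp2 in step 5.

**Step 4**
Reactants: 4 (5S,6S)-6-hydroxy-2,3-dimethyl-5-(prop-1-en-2-yl)cyclohex-2-en-1-one
Product: 5 (5S,6S)-6-methoxy-2,3-dimethyl-5-(prop-1-en-2-yl)cyclohex-2-en-1-one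
Conditions: MeI, Ag2O, MeCN, 40 °C, dark
Reagents that add atoms: iodomethane, CI
Why: Purdie O-methylation under non-basic conditions converts the α-ketol into a robust methyl ether without ketol rearrangement.

**Step 5**
Reactants: 5 (5S,6S)-6-methoxy-2,3-dimethyl-5-(prop-1-en-2-yl)cyclohex-2-en-1-one
Product: 9 (1R,3R,4S,7S)-1-methoxy-3,4-dimethyl-7-(prop-1-en-2-yl)bicyclo[2.2.2]oct-5-en-2-one, via silyl dienol ether 6 (not isolated), via sulfoxide cycloadduct 7 (not isolated), via bicyclic silyl enol ether 8 (not isolated)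
Conditions: LiN(iPr)2, Me3SiCl, THF, −78 °C; solvent swap; PhS(O)CH=CH2, NaHCO3, toluene, 110 °C; then K2CO3 (cat.), MeOH, 23 °C
Reagents that add atoms: phenyl vinyl sulfoxide, C=CS(=O)c1ccccc1
Why: Diels–Alder reaction of the electron-rich 1-methoxy-2-silyloxy diene with the acetylene equivalent occurs on the face opposite the adjacent isopropenyl group and sets the quaternary methyl-bearing bridgehead; thermal sulfoxide syn-elimination then gives the bridge alkene, and methanolysis of the silyl enol ether with base equilibration places the C3 methyl on the alkene side.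

**Step 6**
Reactants: 9 (1R,3R,4S,7S)-1-methoxy-3,4-dimethyl-7-(prop-1-en-2-yl)bicyclo[2.2.2]oct-5-en-2-one
Product: 10 (1R,2S,3R,4S,7S)-2-ethenyl-1-methoxy-3,4-dimethyl-7-(prop-1-en-2-yl)bicyclo[2.2.2]oct-5-en-2-ol
Conditions: CH2=CHMgBr, CeCl3, THF, −78 °C
Reagents that add atoms: vinylmagnesium bromide, C=C[Mg]Br
Why: Cerium-mediated Grignard addition attacks the ketone from the alkene-bridge face, because the other face is blocked by the isopropenyl group on the saturated bridge; this puts the vinyl group syn to the C5=C6 bridge as the rearrangement needs.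

**Step 7**
Reactants: 10 (1R,2S,3R,4S,7S)-2-ethenyl-1-methoxy-3,4-dimethyl-7-(prop-1-en-2-yl)bicyclo[2.2.2]oct-5-en-2-ol
Product: 13 cis-fused 8-methoxyeremophila-8,11-dien-3-one (4β-Me; 5β-Me; 7α-isopropenyl; 10β-H), via potassium alkoxide 11 (not isolated), via potassium enolate 12 (not isolated)
Conditions: KH, 18-crown-6, THF, 0 → 23 °C; cold pH 7 aqueous buffer
Reagents that add atoms: none
Why: Anionic oxy-Cope [3,3] rearrangement through the enforced boat breaks C3–C8 and forms C1–C10, giving the whole decalin with the C5 methyl trans to the C7 isopropenyl group (both fixed in the bicycle), a cis ring fusion and a regiodefined C8 methyl enol ether.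

**Step 8**
Reactants: 13 cis-fused 8-methoxyeremophila-8,11-dien-3-one
Product: 14 eremophila-9,11-diene-3,8-dione (4β-Me; 5β-Me; 7α-isopropenyl)
Conditions: DDQ, CH2Cl2/pH 7 aqueous buffer, 0 → 23 °C
Reagents that add atoms: water, O
Why: DDQ abstracts the allylic C10 hydride of the enol ether to give a conjugated oxocarbenium ion that water hydrolyses to the Δ9(10)-8-enone (enol ether dehydrogenation), which removes the wrongly set C10 centre.

**Step 9**
Reactants: 14 eremophila-9,11-diene-3,8-dione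
Product: 16 trans-fused 8-(trimethylsilyloxy)eremophila-8,11-dien-3-one (10α-H), via lithium enolate 15 (not isolated)
Conditions: Li (2.2 equiv), tBuOH (1.0 equiv), NH3/THF, −78 °C; isoprene; then Me3SiCl, Et3N, THF, −78 → 0 °C
Reagents that add atoms: chlorotrimethylsilane, C[Si](C)(C)Cl
Why: Dissolving-metal (Birch-type) reduction of the enone, which is reduced far more easily than the saturated ketone, protonates C10 axially to give the trans-decalin and leaves the Δ8 lithium enolate, trapped regiospecifically as its silyl enol ether.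

**Step 10**
Reactants: 16 trans-fused 8-(trimethylsilyloxy)eremophila-8,11-dien-3-one
Product: 18 9α-hydroxyeremophil-11-ene-3,8-dione (10α-H), via silyloxy ketone 17 (not isolated)
Conditions: mCPBA (1.05 equiv), NaHCO3, CH2Cl2, −20 °C; then citric acid, MeOH, 0 °C
Reagents that add atoms: 3-chloroperbenzoic acid, OOC(=O)c1cccc(Cl)c1
Why: Rubottom oxidation: the silyl enol ether is epoxidised much faster than the isopropenyl group, from the α face opposite the axial C5 methyl, so the new C9 hydroxyl is α (equatorial).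

**Step 11**
Reactants: 18 9α-hydroxyeremophil-11-ene-3,8-dione
Product: 19 eremophil-11-ene-3β,8α,9α-triol
Conditions: LiBH(sBu)3 (3.5 equiv), THF, −78 °C; aqueous work-up
Reagents that add atoms: none
Why: The bulky borohydride attacks both ring ketones from the equatorial direction and gives the axial alcohols, 8α-OH (cis to 9α-OH and to the isopropenyl group) and 3β-OH.

**Step 12**
Reactants: 19 eremophil-11-ene-3β,8α,9α-triol
Product: 20 8α,9α-(isopropylidenedioxy)eremophil-11-en-3β-ol
Conditions: Me2C(OMe)2, PPTS (cat.), CH2Cl2, 23 °C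
Reagents that add atoms: 2,2-dimethoxypropane, COC(C)(C)OC
Why: Only the cis-vicinal 8,9-diol can close a five-membered acetonide (transacetalisation), which leaves the 3β-hydroxyl free.

**Step 13**
Reactants: 20 8α,9α-(isopropylidenedioxy)eremophil-11-en-3β-ol; 21 [bis(2,2,2-trifluoroethoxy)phosphoryl]acetic acid
Product: 22 8α,9α-(isopropylidenedioxy)eremophil-11-en-3α-yl [bis(2,2,2-trifluoroethoxy)phosphoryl]acetate
Conditions: PPh3, DIAD, toluene, 0 → 23 °C
Reagents that add atoms: none
Why: Mitsunobu esterification displaces the activated axial 3β-oxygen with inversion, giving the equatorial 3α-ester of the target configuration.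

**Step 14**
Reactants: 23 methyl (R)-2-hydroxybutanoate
Product: 24 (2R)-2-hydroxy-N-methoxy-N-methylbutanamide
Conditions: MeNH(OMe)·HCl, iPrMgCl, THF, −20 → 0 °C
Reagents that add atoms: N,O-dimethylhydroxylamine hydrochloride, CNOC.Cl
Why: Magnesium amide aminolysis of the ester gives the Weinreb amide without touching the stereocentre.

**Step 15**
Reactants: 24 (2R)-2-hydroxy-N-methoxy-N-methylbutanamide; 25 angelic acid
Product: 27 (2R)-1-[methoxy(methyl)amino]-1-oxobutan-2-yl (2Z)-2-methylbut-2-enoate, via mixed anhydride 26 (not isolated)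
Conditions: 2,4,6-trichlorobenzoyl chloride, Et3N, toluene, 23 °C; then 24, 80 °C
Reagents that add atoms: none
Why: Yamaguchi esterification through the mixed anhydride, run without a nucleophilic catalyst, acylates the secondary alcohol while keeping the Z (angelate) geometry.

**Step 16**
Reactants: 27 (2R)-1-[methoxy(methyl)amino]-1-oxobutan-2-yl (2Z)-2-methylbut-2-enoate
Product: 28 (2R)-1-oxobutan-2-yl (2Z)-2-methylbut-2-enoate
Conditions: Cp2Zr(H)Cl, THF, 23 °C, 20 min; used at once
Reagents that add atoms: none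
Why: Hydrozirconation of the amide carbonyl gives a stable hemiaminal zirconate that releases the aldehyde on work-up; the ester and the trisubstituted alkene react far more slowly and the α-centre is not epimerised.

**Step 17**
Reactants: 22 8α,9α-(isopropylidenedioxy)eremophil-11-en-3α-yl [bis(2,2,2-trifluoroethoxy)phosphoryl]acetate; 28 (2R)-1-oxobutan-2-yl (2Z)-2-methylbut-2-enoate
Product: 29 8α,9α-(isopropylidenedioxy)eremophil-11-en-3α-yl (2Z,4R)-4-[(2Z)-2-methylbut-2-enoyloxy]hex-2-enoate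
Conditions: KN(SiMe3)2, 18-crown-6, THF, −78 °C; then 28, −78 °C
Reagents that add atoms: none
Why: Still–Gennari olefination with the trifluoroethyl phosphonate and a dissociated potassium counter-ion eliminates kinetically to the Z-enoate; the pre-formed anion at −78 °C spares the α-acyloxy stereocentre.

**Step 18**
Reactants: 29 8α,9α-(isopropylidenedioxy)eremophil-11-en-3α-yl (2Z,4R)-4-[(2Z)-2-methylbut-2-enoyloxy]hex-2-enoate
Product: 30 (3R,4R,5R,7S,8R,9S,10R)-8,9-dihydroxyeremophil-11-en-3-yl (2Z,4R)-4-[(2Z)-2-methylbut-2-enoyloxy]hex-2-enoate (CNP0382739.1)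
Conditions: AcOH/H2O/THF (3:1:1), 40 °C
Reagents that add atoms: none
Why: Mild acid hydrolysis removes the acetonide without cleaving or isomerising the two unsaturated esters.

**Compound list**

1 | (S)-(+)-carvone | CC1=CC[C@@H](CC1=O)C(C)=C | starting material
2 | (1S,5S)-1,2-dimethyl-5-(prop-1-en-2-yl)cyclohex-2-en-1-ol (major epimer) | CC1=CC[C@@H](C[C@]1(C)O)C(C)=C | intermediate
3 | (5R)-2,3-dimethyl-5-(prop-1-en-2-yl)cyclohex-2-en-1-one | CC1=C(C)C[C@H](CC1=O)C(C)=C | intermediate
4 | (5S,6S)-6-hydroxy-2,3-dimethyl-5-(prop-1-en-2-yl)cyclohex-2-en-1-one | CC1=C(C)C[C@H]([C@H](O)C1=O)C(C)=C | intermediate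
5 | (5S,6S)-6-methoxy-2,3-dimethyl-5-(prop-1-en-2-yl)cyclohex-2-en-1-one | CC1=C(C)C[C@H]([C@H](OC)C1=O)C(C)=C | intermediate
6 | [(6S)-1-methoxy-3,4-dimethyl-6-(prop-1-en-2-yl)cyclohexa-1,3-dien-2-yl]oxytrimethylsilane (silyl dienol ether) | CC1=C(C)C[C@H](C(OC)=C1O[Si](C)(C)C)C(C)=C | intermediate
7 | sulfoxide cycloadduct: 1-methoxy-3,4-dimethyl-6-(phenylsulfinyl)-7-(prop-1-en-2-yl)-2-(trimethylsilyloxy)bicyclo[2.2.2]oct-2-ene, new bridge anti to isopropenyl (sulfinyl regio- and stereoisomers) | CO[C@]12C(O[Si](C)(C)C)=C(C)[C@](C)(CC1S(=O)c3ccccc3)C[C@H]2C(C)=C | intermediate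
8 | 1-methoxy-3,4-dimethyl-7-(prop-1-en-2-yl)-2-(trimethylsilyloxy)bicyclo[2.2.2]octa-2,5-diene (bicyclic silyl enol ether) | CO[C@]12C(O[Si](C)(C)C)=C(C)[C@](C)(C=C1)C[C@H]2C(C)=C | intermediate
9 | (1R,3R,4S,7S)-1-methoxy-3,4-dimethyl-7-(prop-1-en-2-yl)bicyclo[2.2.2]oct-5-en-2-one | CO[C@]12C(=O)[C@H](C)[C@](C)(C=C1)C[C@H]2C(C)=C | intermediate
10 | (1R,2S,3R,4S,7S)-2-ethenyl-1-methoxy-3,4-dimethyl-7-(prop-1-en-2-yl)bicyclo[2.2.2]oct-5-en-2-ol | CO[C@]12[C@](O)(C=C)[C@H](C)[C@](C)(C=C1)C[C@H]2C(C)=C | intermediate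
11 | potassium alkoxide of 10 | CO[C@]12[C@]([O-])(C=C)[C@H](C)[C@](C)(C=C1)C[C@H]2C(C)=C.[K+] | intermediate
12 | potassium Δ2-enolate of 13 | C=C(C)[C@@H]1C[C@]2(C)[C@@H](C)C([O-])=CC[C@@H]2C=C1OC.[K+] | intermediate
13 | cis-fused 8-methoxyeremophila-8,11-dien-3-one (4β-Me; 5β-Me; 7α-isopropenyl; 10β-H) | C=C(C)[C@@H]1C[C@]2(C)[C@@H](C)C(=O)CC[C@@H]2C=C1OC | intermediate
14 | eremophila-9,11-diene-3,8-dione (4β-Me; 5β-Me; 7α-isopropenyl) | C=C(C)[C@@H]1C[C@]2(C)[C@@H](C)C(=O)CCC2=CC1=O | intermediate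
15 | lithium Δ8-enolate of the trans-fused 3,8-dione | C=C(C)[C@@H]1C[C@]2(C)[C@@H](C)C(=O)CC[C@H]2C=C1[O-].[Li+] | intermediate
16 | trans-fused 8-(trimethylsilyloxy)eremophila-8,11-dien-3-one (10α-H) | C=C(C)[C@@H]1C[C@]2(C)[C@@H](C)C(=O)CC[C@H]2C=C1O[Si](C)(C)C | intermediate
17 | 9α-(trimethylsilyloxy)eremophil-11-ene-3,8-dione | C=C(C)[C@@H]1C[C@]2(C)[C@@H](C)C(=O)CC[C@H]2[C@H](O[Si](C)(C)C)C1=O | intermediate
18 | 9α-hydroxyeremophil-11-ene-3,8-dione (10α-H) | C=C(C)[C@@H]1C[C@]2(C)[C@@H](C)C(=O)CC[C@H]2[C@H](O)C1=O | intermediate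
19 | eremophil-11-ene-3β,8α,9α-triol | C=C(C)[C@@H]1C[C@]2(C)[C@@H](C)[C@@H](O)CC[C@H]2[C@H](O)[C@@H]1O | intermediate
20 | 8α,9α-(isopropylidenedioxy)eremophil-11-en-3β-ol | C=C(C)[C@@H]1C[C@]2(C)[C@@H](C)[C@@H](O)CC[C@H]2[C@@H]3OC(C)(C)O[C@H]13 | intermediate
21 | [bis(2,2,2-trifluoroethoxy)phosphoryl]acetic acid | OC(=O)CP(=O)(OCC(F)(F)F)OCC(F)(F)F | starting material
22 | 8α,9α-(isopropylidenedioxy)eremophil-11-en-3α-yl [bis(2,2,2-trifluoroethoxy)phosphoryl]acetate | C=C(C)[C@@H]1C[C@]2(C)[C@@H](C)[C@H](OC(=O)CP(=O)(OCC(F)(F)F)OCC(F)(F)F)CC[C@H]2[C@@H]3OC(C)(C)O[C@H]13 | intermediate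
23 | methyl (R)-2-hydroxybutanoate | CC[C@@H](O)C(=O)OC | starting material
24 | (2R)-2-hydroxy-N-methoxy-N-methylbutanamide | CC[C@@H](O)C(=O)N(C)OC | intermediate
25 | angelic acid [(2Z)-2-methylbut-2-enoic acid] | C/C=C(/C)C(=O)O | starting material
26 | (2Z)-2-methylbut-2-enoic 2,4,6-trichlorobenzoic anhydride | C/C=C(/C)C(=O)OC(=O)c1c(Cl)cc(Cl)cc1Cl | intermediate
27 | (2R)-1-[methoxy(methyl)amino]-1-oxobutan-2-yl (2Z)-2-methylbut-2-enoate | CC[C@@H](OC(=O)/C(C)=C\C)C(=O)N(C)OC | intermediate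
28 | (2R)-1-oxobutan-2-yl (2Z)-2-methylbut-2-enoate | CC[C@@H](OC(=O)/C(C)=C\C)C=O | intermediate
29 | 8α,9α-(isopropylidenedioxy)eremophil-11-en-3α-yl (2Z,4R)-4-[(2Z)-2-methylbut-2-enoyloxy]hex-2-enoate | C=C(C)[C@@H]1C[C@]2(C)[C@@H](C)[C@H](OC(=O)/C=C\[C@@H](CC)OC(=O)/C(C)=C\C)CC[C@H]2[C@@H]3OC(C)(C)O[C@H]13 | intermediate
30 | (3R,4R,5R,7S,8R,9S,10R)-8,9-dihydroxyeremophil-11-en-3-yl (2Z,4R)-4-[(2Z)-2-methylbut-2-enoyloxy]hex-2-enoate | C=C(C)[C@@H]1C[C@]2(C)[C@@H](C)[C@H](OC(=O)/C=C\[C@@H](CC)OC(=O)/C(C)=C\C)CC[C@H]2[C@H](O)[C@@H]1O | target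

**Step count and risks**

Total: 18 steps. Longest linear sequence: 15 steps (steps 1–13, 17, 18); the aldehyde 28 is made in 3 steps (14–16).

The three steps most likely to fail:

Step 5. The diene is hindered at both termini, phenyl vinyl sulfoxide is a sluggish dienophile, and the bicyclo[2.2.2]octadiene 8 can lose its saturated bridge by retro-Diels–Alder aromatisation at 110 °C. The fallback sets out from 5 and uses a far more reactive alkyne dienophile with reductive unmasking. The silyl dienol ether 6 is made as before and treated with ethynyl p-tolyl sulfone in CH2Cl2 at 23–40 °C to give the bicyclic vinyl sulfone diene F1. Cold 1 M HCl in THF hydrolyses the enol ether to the keto vinyl sulfone F2. Sodium amalgam (Na/Hg) with Na2HPO4 in MeOH/THF at −20 °C removes the sulfonyl group, and K2CO3 in MeOH then equilibrates C3; the route is rejoined at 9.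

Step 8. Hydride abstraction by DDQ from a simple methyl enol ether may lose out to plain hydrolysis or to attack at the doubly allylic C7–H. The fallback sets out from 13 and goes through halogenation and elimination instead. NBS with NaHCO3 in THF/H2O at 0 °C converts the enol ether into the 9-bromo-3,8-dione F3. Li2CO3 and LiBr in DMF at 100 °C then eliminate HBr towards C10, and the route is rejoined at 14.

Step 9. The saturated C3 ketone may be partly reduced or may consume base while the enone is reduced, and the enolate must survive the single equivalent of proton donor. The fallback sets out from 14 and removes the competing ketone first. LiAlH(OtBu)3 in THF at −78 °C reduces only the saturated ketone, from the equatorial side, to the 3β-hydroxy enone F4. Li/NH3 with tBuOH followed by Me3SiCl/Et3N gives the trans-fused bis-silyl compound F5. Rubottom oxidation (mCPBA, then citric acid/MeOH) gives the 3β,9α-dihydroxy-8-ketone F6, and LiBH(sBu)3 reduces it to the triol; the route is rejoined at 19.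

**Further compounds**

F1 | step 5 | 1-methoxy-3,4-dimethyl-6-(4-methylphenylsulfonyl)-7-(prop-1-en-2-yl)-2-(trimethylsilyloxy)bicyclo[2.2.2]octa-2,5-diene (sulfonyl regioisomers) | CO[C@]12C(O[Si](C)(C)C)=C(C)[C@](C)(C=C1S(=O)(=O)c3ccc(C)cc3)C[C@H]2C(C)=C
F2 | step 5 | 1-methoxy-3,4-dimethyl-6-(4-methylphenylsulfonyl)-7-(prop-1-en-2-yl)bicyclo[2.2.2]oct-5-en-2-one (C3 epimers) | CO[C@]12C(=O)C(C)[C@](C)(C=C1S(=O)(=O)c3ccc(C)cc3)C[C@H]2C(C)=C
F3 | step 8 | cis-fused 9-bromoeremophil-11-ene-3,8-dione (C9 epimers) | C=C(C)[C@@H]1C[C@]2(C)[C@@H](C)C(=O)CC[C@@H]2C(Br)C1=O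
F4 | step 9 | 3β-hydroxyeremophila-9,11-dien-8-one | C=C(C)[C@@H]1C[C@]2(C)[C@@H](C)[C@@H](O)CCC2=CC1=O
F5 | step 9 | trans-fused 3β,8-bis(trimethylsilyloxy)eremophila-8,11-diene | C=C(C)[C@@H]1C[C@]2(C)[C@@H](C)[C@@H](O[Si](C)(C)C)CC[C@H]2C=C1O[Si](C)(C)C
F6 | step 9 | 3β,9α-dihydroxyeremophil-11-en-8-one | C=C(C)[C@@H]1C[C@]2(C)[C@@H](C)[C@@H](O)CC[C@H]2[C@H](O)C1=O
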